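Theta's plateau, read as the mean of its late readings, stands at 15.5 %, and eta, charged with twice theta's coupling partner at equal catalyst, reads 26.3 % in the same way, which is 1.70 times as high.

| flask | starting material | coupling partner | free catalyst | remark | time |
|---|---|---|---|---|---|
| eta | 0.20 M | 0.20 M | 0.28 mM | run made earlier |  |
| theta | 0.20 M | 0.10 M | 0.28 mM | run made earlier |  |
| epsilon | 0.20 M | 0.15 M | 0.28 mM | run made earlier |  |
| beta | 0.20 M | 0.20 M | 0.42 mM | run made earlier |  |
| noon | 0.20 M | 0.200 M (fed, over 5.0 h) | 0.28 mM | all else is in the flask from the start; the feed brings no volume worth counting | 4.0 d |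
| winter | 0.20 M (fed, over 20 h) | 0.200 M | 0.28 mM | all else is in the flask from the start; the feed brings no volume worth counting | 4.0 d |
| dawn | 0.20 M | 0.200 M (fed, over 20 h) | 0.28 mM | all else is in the flask from the start; the feed brings no volume worth counting | 4.0 d |
| autumn | 0.20 M | 0.200 M | 0.28 mM | everything together at the start | 4.0 d |

| run | time / d | product / % |
|---|---|---|
| eta | 0.250 | 12.7 |
| eta | 0.833 | 23.6 |
| eta | 1.25 | 26.0 |
| eta | 2.00 | 25.7 |
| eta | 3.00 | 26.4 |
| eta | 4.00 | 26.8 |
| theta | 0.250 | 8.1 |
| theta | 0.417 | 11.0 |
| theta | 0.625 | 13.6 |
| theta | 1.25 | 15.4 |
| theta | 2.08 | 15.9 |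
| theta | 3.00 | 15.1 |
| epsilon | 0.500 | 16.5 |
| epsilon | 1.04 | 20.4 |
| epsilon | 1.67 | 21.1 |
| epsilon | 2.00 | 20.9 |
| epsilon | 2.50 | 22.4 |
| epsilon | 3.00 | 21.4 |
| beta | 0.250 | 19.1 |
| beta | 0.500 | 28.3 |
| beta | 0.833 | 32.9 |
| beta | 1.67 | 33.8 |
| beta | 3.00 | 35.0 |

(each reading ± 0.5 percentage points)

- what may be going on: catalyst intermediate C <-> free catalyst + product; catalyst intermediate A -> catalyst intermediate B; coupling partner -> decomposed reagent; coupling partner + catalyst intermediate B -> catalyst intermediate C; coupling partner <-> dormant form; starting material + free catalyst <-> catalyst intermediate A

- which flask leads in amount of product, in percent of the starting material charged ("all alike" within 1.5 percentage points) (noon / winter / dawn / autumn / all alike)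
- how much product is there at the end, in percent of the starting material charged: noon
- how much product is there at the end, in percent of the starting material charged: winter
- how much product is there at the end, in percent of the starting material charged: dawn
- how much product is there at the end, in percent of the starting material charged: autumn

What stops eta? Its starting material has not run out: about 73.7 % of it remains on the plateau, reckoning one product per starting material. My candidate for the limiting reagent is the coupling partner, which can decompose without ever meeting the catalyst.

How would you measure that loss? Suppose product forms in step with a partner that loses a steady fraction per unit time. Then the product still to come halves at equal intervals. From eta's first reading, 14 percentage points is still to come at 0.250 d, which gives 0.263 d. I call this reading T, the partner half-life: the time in which the product still to come falls to half.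

Isn't one reading weak ground? It is, so try a second one. T predicts 23.4 % at 0.833 d, and eta reads 23.6 %, which lies within the scatter.

What does T say of the feeds? Count n, the number of half-lives in a period. Winter's feed of starting material lasts 3.17 half-lives with all the partner in from the start, so I expect 11.1 % of the partner at its end. Noon's partner feed lasts 0.793 half-lives, and steady feeding against that loss should leave 76.9 % of the charge at its end. These are amounts of partner, not yields, and for yields I take the forecast.

The forecast names dawn as leader, with 28.2 % for noon, 15 % for winter, 30 % for dawn and 26.7 % for autumn. Of winter it says “Feeding starting material starves the catalyst while partner decays”.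

The flasks end with 31.5 % in dawn, the leader, 28.5 % in noon, 27.1 % in autumn and 20.2 % in winter.

    catalyst intermediate C ⇌ free catalyst + product (K = 0.450 M, k = 2220 h⁻¹)
    catalyst intermediate A → catalyst intermediate B (k = 48.7 h⁻¹)
    coupling partner → decomposed reagent (k = 0.104 h⁻¹)
    coupling partner + catalyst intermediate B → catalyst intermediate C (k = 234 M⁻¹ h⁻¹)
    coupling partner ⇌ dormant form (K = 0.800, k = 0.0107 h⁻¹)
    starting material + free catalyst ⇌ catalyst intermediate A (K = 11.0 M⁻¹, k = 12700 M⁻¹ h⁻¹)

Winter had reached 17.0 % of product by the end of its feed at 0.833 d, and it ends at 20.2 %. The count of 3.17 half-lives put winter's partner at 11.1 % at that moment, and the flask held 5.14 %, less than the count. In noon, the count over 0.793 half-lives gave 76.9 %, and at 0.208 d the flask held less, 70.0 % of its own charge of partner.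

The runs were computed for an exercise; scatter was added.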